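**Retrosynthetic overview**

1. The strategy rests on the oxolane ring (O1, C2, C3, C4, C5). C3 carries the CH2O–caffeoyl carbon and C4 the benzylic CH2; these two exocyclic carbons are cis to each other and both trans to the guaiacyl group on C2. That is the pattern left by a syn addition of two one-carbon units to the C3=C4 bond of a 2-aryl-2,5-dihydrofuran on the face away from the aryl group.
2. Disconnections, last to first: the caffeate C–O bond (esterification); the C4 CH2–aryl bond (nickel cross-electrophile coupling of a primary iodide with an aryl bromide); the C3–C and C4–C bonds together (palladium-catalysed oxidative bis(methoxycarbonylation) with CO); the C2–aryl bond (asymmetric Heck arylation of 2,3-dihydrofuran).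
3. The oxolane is bought as 2,3-dihydrofuran and no ring is formed in the route. C2 is set by the Heck ligand, C3 and C4 by the carbonylation, and the two esters are then told apart by the different crowding at C3 and C4.
4. The phenols travel as silyl ethers (triisopropylsilyl on both guaiacyl rings, tert-butyldimethylsilyl on the caffeate) and are freed together at the end with buffered fluoride.

Key step: step 5

Remarks on the chemistry:
- The ring positions O1, C2 (aryl), C3, C4, C5 are used with this numbering for every oxolane in the route.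
- The guaiacyl phenols are carried as triisopropylsilyl ethers because these should resist the mild base and acid of steps 2, 5 and 6 better than smaller silyl ethers.
- Assumption: the (S)-configured tert-butyl phosphinooxazoline is taken to give the (R)-2-aryl-2,5-dihydrofuran, as expected by analogy with simple aryl triflates; if the sense is the opposite, the (R) ligand is used and nothing else changes.

**Route**

Step 1
Reactants: 1 vanillin (4-hydroxy-3-methoxybenzaldehyde)
Product: 2 3-methoxy-4-(triisopropylsilyloxy)benzaldehyde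
Conditions: TIPSCl, imidazole, DMF, rt
Reagents that add atoms: triisopropylsilyl chloride, CC(C)[Si](Cl)(C(C)C)C(C)C
Why: Silylation of a phenol with a silyl chloride and imidazole is routine, and the bulky silyl ether should survive every step up to the final fluoride treatment.

Step 2
Reactants: 2 3-methoxy-4-(triisopropylsilyloxy)benzaldehyde
Product: 4 3-methoxy-4-(triisopropylsilyloxy)phenol, via aryl formate 3 (not isolated)
Conditions: mCPBA, CH2Cl2, rt; then Et3N, MeOH, rt
Reagents that add atoms: meta-chloroperoxybenzoic acid, OOC(=O)c1cccc(Cl)c1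
Why: Baeyer–Villiger (Dakin-type) oxidation of an electron-rich benzaldehyde proceeds with aryl migration to the formate, which is methanolysed under conditions too mild to touch the aryl silyl ether.

Step 3
Reactants: 4 3-methoxy-4-(triisopropylsilyloxy)phenol
Product: 5 3-methoxy-4-(triisopropylsilyloxy)phenyl trifluoromethanesulfonate
Conditions: Tf2O, pyridine, CH2Cl2, 0 °C
Reagents that add atoms: trifluoromethanesulfonic anhydride, O=S(=O)(OS(=O)(=O)C(F)(F)F)C(F)(F)F
Why: Triflation of a phenol gives the aryl triflate, the electrophile that enters the cationic pathway of the asymmetric Heck reaction.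

Step 4
Reactants: 5 3-methoxy-4-(triisopropylsilyloxy)phenyl trifluoromethanesulfonate; 6 2,3-dihydrofuran (in excess)
Product: 7 (R)-2-[3-methoxy-4-(triisopropylsilyloxy)phenyl]-2,5-dihydrofuran
Conditions: Pd2(dba)3 (1.5 mol%), (S)-4-tert-butyl-2-[2-(diphenylphosphino)phenyl]-4,5-dihydrooxazole (6 mol%), iPr2NEt, THF, 70 °C
Reagents that add atoms: none
Why: Asymmetric Heck arylation: the cationic arylpalladium from the triflate delivers the aryl group to the oxygen-bearing alkene carbon of 6 (the future C2) under control of the chiral P,N ligand, and β-hydride elimination away from the new centre followed by release of the alkene without reinsertion leaves the C3=C4 (2,5-dihydro) isomer.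

Step 5
Reactants: 7 (R)-2-[3-methoxy-4-(triisopropylsilyloxy)phenyl]-2,5-dihydrofuran
Product: 8 dimethyl (2R,3R,4S)-2-[3-methoxy-4-(triisopropylsilyloxy)phenyl]oxolane-3,4-dicarboxylate (esters cis to each other, both trans to the aryl group)
Conditions: Pd(OCOCF3)2 (5 mol%), N,N'-bis(2,6-dimethylphenyl)butane-2,3-diimine (5.5 mol%), p-benzoquinone (1.5 equiv), TsOH·H2O (2 mol%), CO (4 bar), MeOH/THF 7:1, 20 °C
Reagents that add atoms: carbon monoxide, [C-]#[O+]; methanol, CO
Why: A methoxycarbonyl–palladium species formed from divalent palladium, methanol and CO binds the C3=C4 bond on the face opposite the C2 aryl group and inserts it syn; CO then inserts into the new alkyl–palladium bond with retention, methanolysis of the acyl releases the second ester on the same face, and benzoquinone returns zerovalent palladium to the divalent state. The closest known reaction type is the diimine–palladium oxidative bis(alkoxycarbonylation) of cyclic and 1,2-disubstituted alkenes to syn succinates, applied here to a 2-aryl-2,5-dihydrofuran. No ring is closed. C3 and C4 are created together: their cis relation follows from the syn mechanism, and their relation to C2 (both esters trans to the aryl group) from substrate control, the aryl group on the neighbouring carbon blocking one face of the nearly flat ring. Regiochemistry does not arise because both alkene carbons receive the same group, so the step needs only facial selectivity and carbonylation faster than β-hydride elimination toward C2 or C5, which the chelating diimine and the CO pressure should secure by leaving no free cis site. The sulfonic acid is kept at catalyst level because the C2–O bond of 7 is both allylic and benzylic and could ionise in acidic methanol.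

Step 6
Reactants: 8 dimethyl (2R,3R,4S)-2-aryl-oxolane-3,4-dicarboxylate
Product: 9 (3S,4R,5R)-4-(methoxycarbonyl)-5-[3-methoxy-4-(triisopropylsilyloxy)phenyl]oxolane-3-carboxylic acid (route numbering: C4 carboxylic acid, C3 methyl ester)
Conditions: Me3SnOH (3 equiv), 1,2-dichloroethane, 60 °C; cold 0.5 M aq HCl wash
Reagents that add atoms: trimethyltin hydroxide, C[Sn](C)(C)O
Why: Me3SnOH-mediated ester hydrolysis is sensitive to crowding and does not epimerise α-centres, so it should cleave the C4 ester, whose ring neighbour C5 is a CH2, in preference to the C3 ester, which sits between C4 and the aryl-bearing C2.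

Step 7
Reactants: 9 half-ester (C4 acid, C3 methyl ester)
Product: 10 methyl (2R,3R,4R)-4-(hydroxymethyl)-2-[3-methoxy-4-(triisopropylsilyloxy)phenyl]oxolane-3-carboxylate
Conditions: BH3·SMe2, THF, 0 °C; MeOH quench, evaporation below 25 °C, crude used at once
Reagents that add atoms: none
Why: Borane reduces a carboxylic acid through its acyloxyborane much faster than a methyl ester, and the neutral quench without acid or base is chosen so that the cis γ-hydroxy ester is not given time to lactonise.

Step 8
Reactants: 10 methyl (2R,3R,4R)-4-(hydroxymethyl)-2-aryl-oxolane-3-carboxylate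
Product: 11 methyl (2R,3R,4S)-4-(iodomethyl)-2-[3-methoxy-4-(triisopropylsilyloxy)phenyl]oxolane-3-carboxylate
Conditions: I2, PPh3, imidazole, CH2Cl2, 0 °C
Reagents that add atoms: iodine, II
Why: Appel-type iodination converts the primary alcohol by SN2 displacement of the oxyphosphonium group at the exocyclic carbon, so no ring stereocentre is touched.

Step 9
Reactants: 12 4-bromo-2-methoxyphenol
Product: 13 (4-bromo-2-methoxyphenoxy)triisopropylsilane
Conditions: TIPSCl, imidazole, DMF, rt
Reagents that add atoms: triisopropylsilyl chloride, CC(C)[Si](Cl)(C(C)C)C(C)C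
Why: Phenol silylation as in step 1 gives the aryl bromide partner with the same protecting group as the oxolane fragment.

Step 10
Reactants: 11 methyl (2R,3R,4S)-4-(iodomethyl)-2-aryl-oxolane-3-carboxylate; 13 (4-bromo-2-methoxyphenoxy)triisopropylsilane
Product: 14 methyl (2R,3R,4S)-4-[3-methoxy-4-(triisopropylsilyloxy)benzyl]-2-[3-methoxy-4-(triisopropylsilyloxy)phenyl]oxolane-3-carboxylate
Conditions: NiBr2·glyme (10 mol%), 4,4'-di-tert-butyl-2,2'-bipyridine (10 mol%), Zn dust (2 equiv), NaI (0.25 equiv), pyridine (10 mol%), DMA, 60 °C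
Reagents that add atoms: none
Why: Nickel-catalysed reductive cross-electrophile coupling: the aryl bromide adds oxidatively to zerovalent nickel, the primary alkyl radical from the iodide is captured by the arylnickel species, and reductive elimination forms the CH2–aryl bond; the radical sits on the exocyclic carbon, so C3 and C4 keep their configuration and the ester is tolerated.

Step 11
Reactants: 14 methyl (2R,3R,4S)-4-(arylmethyl)-2-aryl-oxolane-3-carboxylate
Product: 15 [(2R,3S,4S)-4-[3-methoxy-4-(triisopropylsilyloxy)benzyl]-2-[3-methoxy-4-(triisopropylsilyloxy)phenyl]oxolan-3-yl]methanol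
Conditions: LiBH4, THF/MeOH, 0 °C to rt
Reagents that add atoms: none
Why: LiBH4 reduces the methyl ester to the primary alcohol without affecting aryl silyl ethers or the benzylic ether, and reduction should be faster than enolisation at C3.

Step 12
Reactants: 16 caffeic acid ((E)-3-(3,4-dihydroxyphenyl)prop-2-enoic acid)
Product: 18 (E)-3-[3,4-bis(tert-butyldimethylsilyloxy)phenyl]prop-2-enoic acid, via silyl ester 17 (not isolated)
Conditions: TBSCl (3.5 equiv), imidazole, DMF, rt; then AcOH, THF/H2O, rt
Reagents that add atoms: tert-butyldimethylsilyl chloride, CC(C)(C)[Si](C)(C)Cl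
Why: Exhaustive silylation followed by hydrolysis of the silyl ester, which is far more labile than the aryl silyl ethers, frees only the carboxylic acid.

Step 13
Reactants: 15 [(2R,3S,4S)-4-(arylmethyl)-2-aryl-oxolan-3-yl]methanol; 18 (E)-3-[3,4-bis(tert-butyldimethylsilyloxy)phenyl]prop-2-enoic acid
Product: 19 [(2R,3S,4S)-4-[3-methoxy-4-(triisopropylsilyloxy)benzyl]-2-[3-methoxy-4-(triisopropylsilyloxy)phenyl]oxolan-3-yl]methyl (E)-3-[3,4-bis(tert-butyldimethylsilyloxy)phenyl]prop-2-enoate
Conditions: EDC·HCl, DMAP (cat.), CH2Cl2, 0 °C to rt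
Reagents that add atoms: none
Why: Steglich esterification of a primary alcohol with a cinnamic acid proceeds under neutral conditions that leave the (E) alkene and all silyl ethers intact.

Step 14
Reactants: 19 fully silylated caffeate
Product: 20 [(2R,3S,4S)-4-(4-hydroxy-3-methoxybenzyl)-2-(4-hydroxy-3-methoxyphenyl)oxolan-3-yl]methyl (E)-3-(3,4-dihydroxyphenyl)prop-2-enoate (target)
Conditions: TBAF/AcOH (1:1, 5 equiv), THF, 0 °C
Reagents that add atoms: none
Why: Fluoride cleaves all four aryl silyl ethers, and buffering with acetic acid keeps the phenols protonated so that neither ester cleavage nor quinone-methide opening of the C2–O bond (which would epimerise C2) is expected.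

**Compound list**

1 | vanillin | COc1cc(C=O)ccc1O | starting material
2 | 3-methoxy-4-(triisopropylsilyloxy)benzaldehyde | COc1cc(C=O)ccc1O[Si](C(C)C)(C(C)C)C(C)C | intermediate
3 | 3-methoxy-4-(triisopropylsilyloxy)phenyl formate | COc1cc(OC=O)ccc1O[Si](C(C)C)(C(C)C)C(C)C | intermediate
4 | 3-methoxy-4-(triisopropylsilyloxy)phenol | COc1cc(O)ccc1O[Si](C(C)C)(C(C)C)C(C)C | intermediate
5 | 3-methoxy-4-(triisopropylsilyloxy)phenyl trifluoromethanesulfonate | COc1cc(OS(=O)(=O)C(F)(F)F)ccc1O[Si](C(C)C)(C(C)C)C(C)C | intermediate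
6 | 2,3-dihydrofuran | C1=COCC1 | starting material
7 | (R)-2-[3-methoxy-4-(triisopropylsilyloxy)phenyl]-2,5-dihydrofuran | C1=C[C@H](c2ccc(O[Si](C(C)C)(C(C)C)C(C)C)c(OC)c2)OC1 | intermediate
8 | dimethyl (2R,3R,4S)-2-[3-methoxy-4-(triisopropylsilyloxy)phenyl]oxolane-3,4-dicarboxylate | COC(=O)[C@@H]1CO[C@@H](c2ccc(O[Si](C(C)C)(C(C)C)C(C)C)c(OC)c2)[C@@H]1C(=O)OC | intermediate
9 | (3S,4R,5R)-4-(methoxycarbonyl)-5-[3-methoxy-4-(triisopropylsilyloxy)phenyl]oxolane-3-carboxylic acid | OC(=O)[C@@H]1CO[C@@H](c2ccc(O[Si](C(C)C)(C(C)C)C(C)C)c(OC)c2)[C@@H]1C(=O)OC | intermediate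
10 | methyl (2R,3R,4R)-4-(hydroxymethyl)-2-[3-methoxy-4-(triisopropylsilyloxy)phenyl]oxolane-3-carboxylate | OC[C@@H]1CO[C@@H](c2ccc(O[Si](C(C)C)(C(C)C)C(C)C)c(OC)c2)[C@@H]1C(=O)OC | intermediate
11 | methyl (2R,3R,4S)-4-(iodomethyl)-2-[3-methoxy-4-(triisopropylsilyloxy)phenyl]oxolane-3-carboxylate | IC[C@@H]1CO[C@@H](c2ccc(O[Si](C(C)C)(C(C)C)C(C)C)c(OC)c2)[C@@H]1C(=O)OC | intermediate
12 | 4-bromo-2-methoxyphenol | COc1cc(Br)ccc1O | starting material
13 | (4-bromo-2-methoxyphenoxy)triisopropylsilane | COc1cc(Br)ccc1O[Si](C(C)C)(C(C)C)C(C)C | intermediate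
14 | methyl (2R,3R,4S)-4-[3-methoxy-4-(triisopropylsilyloxy)benzyl]-2-[3-methoxy-4-(triisopropylsilyloxy)phenyl]oxolane-3-carboxylate | COc1cc(C[C@@H]2CO[C@@H](c3ccc(O[Si](C(C)C)(C(C)C)C(C)C)c(OC)c3)[C@@H]2C(=O)OC)ccc1O[Si](C(C)C)(C(C)C)C(C)C | intermediate
15 | [(2R,3S,4S)-4-[3-methoxy-4-(triisopropylsilyloxy)benzyl]-2-[3-methoxy-4-(triisopropylsilyloxy)phenyl]oxolan-3-yl]methanol | COc1cc(C[C@@H]2CO[C@@H](c3ccc(O[Si](C(C)C)(C(C)C)C(C)C)c(OC)c3)[C@@H]2CO)ccc1O[Si](C(C)C)(C(C)C)C(C)C | intermediate
16 | caffeic acid | O=C(O)/C=C/c1ccc(O)c(O)c1 | starting material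
17 | tert-butyldimethylsilyl (E)-3-[3,4-bis(tert-butyldimethylsilyloxy)phenyl]prop-2-enoate | CC(C)(C)[Si](C)(C)OC(=O)/C=C/c1ccc(O[Si](C)(C)C(C)(C)C)c(O[Si](C)(C)C(C)(C)C)c1 | intermediate
18 | (E)-3-[3,4-bis(tert-butyldimethylsilyloxy)phenyl]prop-2-enoic acid | O=C(O)/C=C/c1ccc(O[Si](C)(C)C(C)(C)C)c(O[Si](C)(C)C(C)(C)C)c1 | intermediate
19 | [(2R,3S,4S)-4-[3-methoxy-4-(triisopropylsilyloxy)benzyl]-2-[3-methoxy-4-(triisopropylsilyloxy)phenyl]oxolan-3-yl]methyl (E)-3-[3,4-bis(tert-butyldimethylsilyloxy)phenyl]prop-2-enoate | COc1cc(C[C@@H]2CO[C@@H](c3ccc(O[Si](C(C)C)(C(C)C)C(C)C)c(OC)c3)[C@@H]2COC(=O)/C=C/c2ccc(O[Si](C)(C)C(C)(C)C)c(O[Si](C)(C)C(C)(C)C)c2)ccc1O[Si](C(C)C)(C(C)C)C(C)C | intermediate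
20 | [(2R,3S,4S)-4-(4-hydroxy-3-methoxybenzyl)-2-(4-hydroxy-3-methoxyphenyl)oxolan-3-yl]methyl (E)-3-(3,4-dihydroxyphenyl)prop-2-enoate | COc1cc(C[C@@H]2CO[C@@H](c3ccc(O)c(OC)c3)[C@@H]2COC(=O)/C=C/c2ccc(O)c(O)c2)ccc1O | target

**Step count**

Total: 14 steps. Longest linear sequence: 12 steps (steps 1–8, 10, 11, 13, 14, from vanillin); steps 9 and 12 are one-step side branches.

**Steps most likely to fail, with fallbacks**

1. Step 5 (bis(methoxycarbonylation)). Three processes could defeat it: β-hydride elimination or alkene migration outrunning CO insertion, acid-promoted ionisation of the allylic, benzylic C2–O bond in methanol, and incomplete discrimination between the two faces. The fallback adds the two carbons by cycloaddition instead and sets out from 7.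
   - Dichloroketene (Cl3CCOCl, Zn–Cu couple, POCl3, Et2O) should add by [2+2] cycloaddition on the face opposite the aryl group to give the cis-fused 7,7-dichloro-2-aryl-3-oxabicyclo[3.2.0]heptan-6-one F1. Either orientation of the ketene serves; the one with the carbonyl carbon on C4 is drawn.
   - Zn in AcOH removes the chlorines to give the cyclobutanone F2.
   - LiN(iPr)2 and TMSCl at −78 °C give the silyl enol ether F3 on the CH2 side.
   - Ozonolysis (O3, CH2Cl2, −78 °C, then Me2S) opens the four-membered ring to the aldehyde acid F4, which is oxidised at once (NaClO2, NaH2PO4, 2-methyl-2-butene) to the cis-diacid F5.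
   - TMSCHN2 in MeOH/toluene gives the dimethyl ester, and the route is rejoined at 8.

2. Step 6 (monohydrolysis). Hydrolysis may take place at the C3 ester instead, or at both esters at similar rates. The fallback makes both half-esters productive and sets out from 8.
   - The hydrolysis is stopped at partial conversion and the two half-esters are separated.
   - The isomeric half-ester F6 (C3 acid, C4 methyl ester) is treated with LiBH4 in THF, which reduces the C4 ester but not the lithium carboxylate, to give the lithium hydroxy carboxylate F7.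
   - Without acidification, F7 is methylated at the carboxylate with MeI in DMF. The product is 10, where the route is rejoined, so the sequence no longer depends on which ester is cleaved.

3. Step 7 (borane reduction, with the iodination of step 8). The cis γ-hydroxy ester may close to the lactone during reduction, work-up or iodination. The fallback accepts the lactone and sets out from 10.
   - Ring closure is completed with catalytic pyridinium p-toluenesulfonate in CH2Cl2 to give the cis-fused lactone F8.
   - Aminolysis with Me2NH·HCl and AlMe3 (CH2Cl2, 0 °C to rt) opens it to the hydroxy dimethylamide F9, whose amide carbonyl re-closes far less readily than an ester.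
   - I2, PPh3 and imidazole give the iodo amide F10, which is used at once.
   - Coupling with 13 under the conditions of step 10 (NiBr2·glyme, 4,4'-di-tert-butyl-2,2'-bipyridine, Zn) gives the benzylated amide F11.
   - LiNH2BH3 in THF reduces the tertiary amide to the primary alcohol. The product is 15, where the route is rejoined, bypassing 11 and 14.

**Further compounds**

F1 | step 5 | 7,7-dichloro-2-[3-methoxy-4-(triisopropylsilyloxy)phenyl]-3-oxabicyclo[3.2.0]heptan-6-one (cis-fused, four-membered ring trans to the aryl group) | O=C1[C@@H]2CO[C@@H](c3ccc(O[Si](C(C)C)(C(C)C)C(C)C)c(OC)c3)[C@@H]2C1(Cl)Cl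
F2 | step 5 | 2-[3-methoxy-4-(triisopropylsilyloxy)phenyl]-3-oxabicyclo[3.2.0]heptan-6-one (same configuration) | O=C1[C@@H]2CO[C@@H](c3ccc(O[Si](C(C)C)(C(C)C)C(C)C)c(OC)c3)[C@@H]2C1
F3 | step 5 | 2-[3-methoxy-4-(triisopropylsilyloxy)phenyl]-6-(trimethylsilyloxy)-3-oxabicyclo[3.2.0]hept-6-ene | C[Si](C)(C)OC=1[C@@H]2CO[C@@H](c3ccc(O[Si](C(C)C)(C(C)C)C(C)C)c(OC)c3)[C@@H]2C=1
F4 | step 5 | 4-formyl-5-[3-methoxy-4-(triisopropylsilyloxy)phenyl]oxolane-3-carboxylic acid (configuration as in 8; C4 acid, C3 aldehyde in route numbering) | OC(=O)[C@@H]1CO[C@@H](c2ccc(O[Si](C(C)C)(C(C)C)C(C)C)c(OC)c2)[C@@H]1C=O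
F5 | step 5 | 2-[3-methoxy-4-(triisopropylsilyloxy)phenyl]oxolane-3,4-dicarboxylic acid (configuration as in 8) | OC(=O)[C@@H]1CO[C@@H](c2ccc(O[Si](C(C)C)(C(C)C)C(C)C)c(OC)c2)[C@@H]1C(=O)O
F6 | step 6 | 4-(methoxycarbonyl)-2-[3-methoxy-4-(triisopropylsilyloxy)phenyl]oxolane-3-carboxylic acid (configuration as in 8; C3 acid, C4 methyl ester) | COC(=O)[C@@H]1CO[C@@H](c2ccc(O[Si](C(C)C)(C(C)C)C(C)C)c(OC)c2)[C@@H]1C(=O)O
F7 | step 6 | lithium 4-(hydroxymethyl)-2-[3-methoxy-4-(triisopropylsilyloxy)phenyl]oxolane-3-carboxylate (configuration as in 10) | OC[C@@H]1CO[C@@H](c2ccc(O[Si](C(C)C)(C(C)C)C(C)C)c(OC)c2)[C@@H]1C(=O)[O-].[Li+]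
F8 | step 7 | 8-[3-methoxy-4-(triisopropylsilyloxy)phenyl]-3,7-dioxabicyclo[3.3.0]octan-2-one (cis-fused lactone, carbonyl on route C3) | O=C1OC[C@@H]2CO[C@@H](c3ccc(O[Si](C(C)C)(C(C)C)C(C)C)c(OC)c3)[C@@H]21
F9 | step 7 | 4-(hydroxymethyl)-2-[3-methoxy-4-(triisopropylsilyloxy)phenyl]-N,N-dimethyloxolane-3-carboxamide (configuration as in 10) | OC[C@@H]1CO[C@@H](c2ccc(O[Si](C(C)C)(C(C)C)C(C)C)c(OC)c2)[C@@H]1C(=O)N(C)C
F10 | step 7 | 4-(iodomethyl)-2-[3-methoxy-4-(triisopropylsilyloxy)phenyl]-N,N-dimethyloxolane-3-carboxamide (configuration as in 11) | IC[C@@H]1CO[C@@H](c2ccc(O[Si](C(C)C)(C(C)C)C(C)C)c(OC)c2)[C@@H]1C(=O)N(C)C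
F11 | step 7 | 4-[3-methoxy-4-(triisopropylsilyloxy)benzyl]-2-[3-methoxy-4-(triisopropylsilyloxy)phenyl]-N,N-dimethyloxolane-3-carboxamide (configuration as in 14) | COc1cc(C[C@@H]2CO[C@@H](c3ccc(O[Si](C(C)C)(C(C)C)C(C)C)c(OC)c3)[C@@H]2C(=O)N(C)C)ccc1O[Si](C(C)C)(C(C)C)C(C)C
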